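**Plan**
- Retrosynthesis: the pyranone is opened at O2–C3 to a 2-(prop-1-ynyl)benzoic acid; then the two bonds on neighbouring benzenoid carbons, C5–CH2 (to ring A) and C4a–C4 (to the propyne unit), are cut together, leaving an aryl iodide, a ring A benzylic bromide and propyne.
- Feature used: C4a and C5 are adjacent on the benzenoid ring of the isocoumarin and C4a lies next to the carboxyl-bearing C8a, so an iodide at C4a has C5–H as its only ortho C–H; palladium relayed by norbornene from C4a reaches C5 and cannot reach C7.
- Both arenes show the same pattern (a carbon substituent flanked by OMe, with an oxygen para to it) and both are drawn from 2,4-dihydroxy-6-iodobenzaldehyde, whose formyl group tells the two phenols apart.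
- Forward: formylation, phenol differentiation, one branch to the iodo ester and one to the ring A bromide, three-component coupling (chain joined, no ring formed), saponification, gold-catalysed 6-endo-dig closure of the pyranone (the only ring made), hydrogenolysis.
- Stereochemistry: the target has no stereocenter; every selectivity question is regiochemical.

Key step: step 11

Remark: the ring A phenol is carried as a tosylate because a 2,4-dialkoxybenzyl bromide with an ortho methoxymethyl group would ionise and close to a phthalan under hot Cs2CO3, and the iodide is built by formylation of an iodoresorcinol ether because directed C–H iodination of the electron-rich benzoic acid would compete with ring iodination para to the methoxy group.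

**Route**

Step 1
Reactants: 1 1-iodo-3,5-dimethoxybenzene
Product: 3 2-iodo-4,6-dimethoxybenzaldehyde, via aryl iminium chloride 2 (not isolated)
Conditions: POCl3, DMF, 0 to 90 °C; then ice/H2O
Reagents that add atoms: N,N-dimethylformamide CN(C)C=O; water O
Why: Vilsmeier–Haack formylation should go para to one methoxy group and ortho to the other, at the carbon beside iodine and not between the two methoxy groups, as is usual for 1-halo-3,5-dimethoxybenzenes, and water hydrolyses the iminium salt to the aldehyde.

Step 2
Reactants: 3 2-iodo-4,6-dimethoxybenzaldehyde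
Product: 4 2,4-dihydroxy-6-iodobenzaldehyde
Conditions: BBr3 (4 equiv), CH2Cl2, −78 °C to rt; then H2O
Reagents that add atoms: none
Why: Lewis-acid cleavage of both aryl methyl ethers by BBr3, the ortho one helped by chelation to the formyl group, should leave the iodide alone because it sits meta to both oxygens and is not prone to protodeiodination.

Step 3
Reactants: 4 2,4-dihydroxy-6-iodobenzaldehyde
Product: 5 4-(benzyloxy)-2-hydroxy-6-iodobenzaldehyde
Conditions: BnBr (1.05 equiv), NaHCO3, MeCN, 60 °C
Reagents that add atoms: benzyl bromide BrCc1ccccc1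
Why: Williamson etherification under weak base should alkylate only the more acidic, unchelated 4-hydroxyl (para to the formyl group), since the 2-hydroxyl is held in a hydrogen bond to the aldehyde.

Step 4
Reactants: 5 4-(benzyloxy)-2-hydroxy-6-iodobenzaldehyde
Product: 6 4-(benzyloxy)-2-hydroxy-6-iodobenzoic acid
Conditions: NaClO2, NaH2PO4, 2-methyl-2-butene, t-BuOH/THF/H2O, 0 °C to rt
Reagents that add atoms: sodium chlorite [Na+].[O-]Cl=O
Why: Pinnick oxidation should convert the aldehyde into the acid without touching iodide or benzyl ether, the alkene scavenger removing the HOCl that would otherwise chlorinate the phenol ring.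

Step 5
Reactants: 6 4-(benzyloxy)-2-hydroxy-6-iodobenzoic acid
Product: 8 methyl 4-(benzyloxy)-2-iodo-6-methoxybenzoate, via hydroxy methyl ester 7 (not isolated)
Conditions: MeI (3 equiv), K2CO3, DMF, 50 °C
Reagents that add atoms: iodomethane CI
Why: Double O-alkylation (Williamson type) should methylate the carboxylate first and the salicylate phenol second, and as both are SN2 reactions at methyl the crowding around the carboxyl group is of no consequence.

Step 6
Reactants: 4 2,4-dihydroxy-6-iodobenzaldehyde
Product: 9 4-formyl-3-hydroxy-5-iodophenyl 4-methylbenzenesulfonate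
Conditions: TsCl (1.05 equiv), K2CO3, acetone, 0 °C to rt
Reagents that add atoms: 4-methylbenzenesulfonyl chloride Cc1ccc(cc1)S(Cl)(=O)=O
Why: O-Sulfonylation under weak base should take place at the unchelated 4-hydroxyl for the same reason as in step 3, and the electron-withdrawing sulfonate is what later tames the benzylic bromide.

Step 7
Reactants: 9 4-formyl-3-hydroxy-5-iodophenyl 4-methylbenzenesulfonate
Product: 10 4-formyl-3-iodo-5-methoxyphenyl 4-methylbenzenesulfonate
Conditions: MeI, K2CO3, acetone, reflux
Reagents that add atoms: iodomethane CI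
Why: Williamson methylation of the remaining chelated phenol should proceed cleanly because aryl tosylates are stable to K2CO3 and MeI.

Step 8
Reactants: 10 4-formyl-3-iodo-5-methoxyphenyl 4-methylbenzenesulfonate
Product: 11 4-formyl-3-methoxy-5-(methoxymethyl)phenyl 4-methylbenzenesulfonate
Conditions: Bu3SnCH2OMe, Pd(PPh3)4 (5 mol %), CuI (10 mol %), DMF, 90 °C
Reagents that add atoms: tributyl(methoxymethyl)stannane CCCC[Sn](CCCC)(CCCC)COC
Why: Stille coupling of the aryl iodide with the α-alkoxymethylstannane, which transfers the methoxymethyl group in preference to butyl, should be selective because Pd(PPh3)4 does not insert into an aryl tosylate and tolerates the aldehyde.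

Step 9
Reactants: 11 4-formyl-3-methoxy-5-(methoxymethyl)phenyl 4-methylbenzenesulfonate
Product: 12 4-(hydroxymethyl)-3-methoxy-5-(methoxymethyl)phenyl 4-methylbenzenesulfonate
Conditions: NaBH4, MeOH/THF, 0 °C
Reagents that add atoms: none
Why: Borohydride reduction of the aldehyde should give the benzylic alcohol while sulfonate and ethers stay inert.

Step 10
Reactants: 12 4-(hydroxymethyl)-3-methoxy-5-(methoxymethyl)phenyl 4-methylbenzenesulfonate
Product: 13 4-(bromomethyl)-3-methoxy-5-(methoxymethyl)phenyl 4-methylbenzenesulfonate
Conditions: CBr4, PPh3, CH2Cl2, 0 °C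
Reagents that add atoms: tetrabromomethane BrC(Br)(Br)Br
Why: Appel bromination under neutral conditions should convert the primary benzylic alcohol into the bromide, and the para tosylate keeps the product from ionising, so that it should be isolable.

Step 11
Reactants: 8 methyl 4-(benzyloxy)-2-iodo-6-methoxybenzoate; 13 4-(bromomethyl)-3-methoxy-5-(methoxymethyl)phenyl 4-methylbenzenesulfonate; 14 propyne
Product: 15 methyl 4-(benzyloxy)-6-methoxy-3-{2-methoxy-6-(methoxymethyl)-4-[(4-methylbenzenesulfonyl)oxy]benzyl}-2-(prop-1-yn-1-yl)benzoate
Conditions: Pd(OAc)2 (10 mol %), P(2-furyl)3 (22 mol %), norbornene (2 equiv), Cs2CO3 (4 equiv), 13 (1.3 equiv), MeCN, 80 °C, sealed tube; propyne (1 M in THF, 3 equiv) added in portions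
Reagents that add atoms: none
Why: Iodide 8 adds oxidatively to zerovalent palladium, norbornene inserts, and the resulting alkylpalladium, a divalent species, can metalate only the one C–H ortho to the former C–I carbon (the future C5), which closes a five-membered palladacycle. Bromide 13 adds to this electron-rich palladacycle in SN2 fashion to give tetravalent palladium, reductive elimination forms the C5–CH2 bond, and, with the ester on one side and the new benzyl group on the other, norbornene is expelled by β-carbon elimination. The arylpalladium left at the former C–I carbon (the future C4a) is alkynylated by propyne and Cs2CO3 in a copper-free Sonogashira-type termination. The closest known reaction type is the Catellani ortho-alkylation of ortho-substituted aryl iodides with alkyl or benzyl halides that ends in alkynylation by a terminal alkyne; no ring closes and no stereocenter forms. The step needs site selectivity, secured because the iodide has a single ortho C–H, and the right order of events, secured because norbornene cannot leave before that position is alkylated and helped by adding propyne in portions so that direct alkynylation of the iodide stays slow. The tosylate keeps 13 from ionising under hot carbonate, and the two ortho substituents of ring A, which slow the SN2 step, also leave no ring A C–H for a competing cyclopalladation to a fluorene.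

Step 12
Reactants: 15 methyl 4-(benzyloxy)-6-methoxy-3-{2-methoxy-6-(methoxymethyl)-4-[(4-methylbenzenesulfonyl)oxy]benzyl}-2-(prop-1-yn-1-yl)benzoate
Product: 16 4-(benzyloxy)-3-[4-hydroxy-2-methoxy-6-(methoxymethyl)benzyl]-6-methoxy-2-(prop-1-yn-1-yl)benzoic acid
Conditions: KOH (10 equiv), EtOH/H2O (4:1), 85 °C; then 1 M HCl, 0 °C
Reagents that add atoms: potassium hydroxide [K+].[OH-]
Why: Saponification with hot KOH should cleave the methyl ester, which is flanked only by a methoxy group and a slim alkyne, and in the same operation hydroxide attacks sulfur and frees the ring A phenol, while the para oxygen of the benzoate stays a benzyl ether so that the ester is not deactivated as a phenoxide.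

Step 13
Reactants: 16 4-(benzyloxy)-3-[4-hydroxy-2-methoxy-6-(methoxymethyl)benzyl]-6-methoxy-2-(prop-1-yn-1-yl)benzoic acid
Product: 17 6-(benzyloxy)-5-[4-hydroxy-2-methoxy-6-(methoxymethyl)benzyl]-8-methoxy-3-methyl-1H-isochromen-1-one
Conditions: Ph3PAuNTf2 (5 mol %), CH2Cl2, rt
Reagents that add atoms: none
Why: In this gold-catalysed cycloisomerisation of a 2-alkynylbenzoic acid, univalent gold activates the alkyne and the carboxyl oxygen should attack the methyl-bearing carbon in the 6-endo-dig mode, favoured because the aryl-bound alkyne carbon gets no donation from the two meta oxygens and because a 5-exo alkylidene phthalide would clash with the neighbouring benzyl group.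

Step 14
Reactants: 17 6-(benzyloxy)-5-[4-hydroxy-2-methoxy-6-(methoxymethyl)benzyl]-8-methoxy-3-methyl-1H-isochromen-1-one
Product: 18 6-hydroxy-5-[4-hydroxy-2-methoxy-6-(methoxymethyl)benzyl]-8-methoxy-3-methyl-1H-isochromen-1-one
Conditions: H2 (1 atm), Pd/C (10 %), EtOAc, rt, stopped when 17 is consumed
Reagents that add atoms: none
Why: Hydrogenolysis of the aryl benzyl ether over Pd/C should be faster than reduction of the conjugated pyranone double bond and than cleavage of the alkyl benzylic methyl ether, so that the target should result.

**Compound list**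
1 | 1-iodo-3,5-dimethoxybenzene | COc1cc(I)cc(OC)c1 | starting material
2 | N-(2-iodo-4,6-dimethoxybenzylidene)-N-methylmethanaminium chloride | C[N+](C)=Cc1c(I)cc(OC)cc1OC.[Cl-] | intermediate
3 | 2-iodo-4,6-dimethoxybenzaldehyde | O=Cc1c(I)cc(OC)cc1OC | intermediate
4 | 2,4-dihydroxy-6-iodobenzaldehyde | O=Cc1c(I)cc(O)cc1O | intermediate
5 | 4-(benzyloxy)-2-hydroxy-6-iodobenzaldehyde | O=Cc1c(I)cc(OCc2ccccc2)cc1O | intermediate
6 | 4-(benzyloxy)-2-hydroxy-6-iodobenzoic acid | OC(=O)c1c(I)cc(OCc2ccccc2)cc1O | intermediate
7 | methyl 4-(benzyloxy)-2-hydroxy-6-iodobenzoate | COC(=O)c1c(I)cc(OCc2ccccc2)cc1O | intermediate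
8 | methyl 4-(benzyloxy)-2-iodo-6-methoxybenzoate | COC(=O)c1c(I)cc(OCc2ccccc2)cc1OC | intermediate
9 | 4-formyl-3-hydroxy-5-iodophenyl 4-methylbenzenesulfonate | O=Cc1c(I)cc(OS(=O)(=O)c2ccc(C)cc2)cc1O | intermediate
10 | 4-formyl-3-iodo-5-methoxyphenyl 4-methylbenzenesulfonate | O=Cc1c(I)cc(OS(=O)(=O)c2ccc(C)cc2)cc1OC | intermediate
11 | 4-formyl-3-methoxy-5-(methoxymethyl)phenyl 4-methylbenzenesulfonate | O=Cc1c(COC)cc(OS(=O)(=O)c2ccc(C)cc2)cc1OC | intermediate
12 | 4-(hydroxymethyl)-3-methoxy-5-(methoxymethyl)phenyl 4-methylbenzenesulfonate | OCc1c(COC)cc(OS(=O)(=O)c2ccc(C)cc2)cc1OC | intermediate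
13 | 4-(bromomethyl)-3-methoxy-5-(methoxymethyl)phenyl 4-methylbenzenesulfonate | BrCc1c(COC)cc(OS(=O)(=O)c2ccc(C)cc2)cc1OC | intermediate
14 | propyne | CC#C | starting material
15 | methyl 4-(benzyloxy)-6-methoxy-3-{2-methoxy-6-(methoxymethyl)-4-[(4-methylbenzenesulfonyl)oxy]benzyl}-2-(prop-1-yn-1-yl)benzoate | CC#Cc1c(Cc2c(COC)cc(OS(=O)(=O)c3ccc(C)cc3)cc2OC)c(OCc2ccccc2)cc(OC)c1C(=O)OC | intermediate
16 | 4-(benzyloxy)-3-[4-hydroxy-2-methoxy-6-(methoxymethyl)benzyl]-6-methoxy-2-(prop-1-yn-1-yl)benzoic acid | CC#Cc1c(Cc2c(COC)cc(O)cc2OC)c(OCc2ccccc2)cc(OC)c1C(=O)O | intermediate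
17 | 6-(benzyloxy)-5-[4-hydroxy-2-methoxy-6-(methoxymethyl)benzyl]-8-methoxy-3-methyl-1H-isochromen-1-one | COCc1cc(O)cc(OC)c1Cc1c(OCc3ccccc3)cc(OC)c2c(=O)oc(C)cc12 | intermediate
18 | 6-hydroxy-5-[4-hydroxy-2-methoxy-6-(methoxymethyl)benzyl]-8-methoxy-3-methyl-1H-isochromen-1-one | COCc1cc(O)cc(OC)c1Cc1c(O)cc(OC)c2c(=O)oc(C)cc12 | target

**Count and risks**
Total step count: 14. Longest linear sequence: 11 steps (steps 1, 2, 6 to 14).

Step 11. Metalation of the C–H flanked by the benzyloxy group may be slow, and the doubly ortho-substituted bromide may add too slowly to the palladacycle. Norbornene-containing products, or direct alkynylation of the iodide, could then take over. The fallback makes the two bonds one after the other, sets out from 8 and 13 and comes back at 15. Sonogashira coupling of 8 with propyne (PdCl2(PPh3)2, CuI, Et3N) would give methyl 4-(benzyloxy)-2-methoxy-6-(prop-1-yn-1-yl)benzoate F1. Bromination with NBS in MeCN, expected para to the methoxy group and beside the alkyne as in other 3,5-dialkoxyaryl systems, would give methyl 4-(benzyloxy)-3-bromo-6-methoxy-2-(prop-1-yn-1-yl)benzoate F2. Bromide 13 would be turned by Zn dust and LiCl in THF into {2-methoxy-6-(methoxymethyl)-4-[(4-methylbenzenesulfonyl)oxy]benzyl}zinc bromide F3, and Negishi coupling of F2 with F3 (Pd(OAc)2, SPhos, THF) would give 15.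

Step 13. The acid may close in the 5-exo mode to an alkylidene phthalide, or lose CO2 under adventitious acid. The fallback changes the nucleophile to the ester carbonyl, sets out from 15 and comes back at 17. Ester 15 would be cyclised directly (catalytic TfOH in 1,2-dichloroethane, or Ph3PAuNTf2 with water), with loss of the ester methyl group, to 4-{[6-(benzyloxy)-8-methoxy-3-methyl-1-oxo-1H-isochromen-5-yl]methyl}-3-methoxy-5-(methoxymethyl)phenyl 4-methylbenzenesulfonate F4. Aqueous KOH in MeOH would cleave the tosylate and open the lactone to 4-(benzyloxy)-3-[4-hydroxy-2-methoxy-6-(methoxymethyl)benzyl]-6-methoxy-2-(2-oxopropyl)benzoic acid F5. Acid-catalysed cyclodehydration (TsOH, toluene, heat) would re-form the pyranone and give 17.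

Step 14. The pyranone C3–C4 double bond may be reduced, or the benzylic methyl ether of ring A hydrogenolysed, before the benzyl ether is gone. The fallback replaces hydrogenation by Lewis-acid debenzylation, sets out from 17 and comes back at 18. BCl3 with pentamethylbenzene as cation scavenger in CH2Cl2 at −78 °C, quenched cold so that the chelated 8-methoxy group is not cleaved, would give 18 directly; this fallback makes no new compound (F0).

Further compounds
F1 | step 11 | methyl 4-(benzyloxy)-2-methoxy-6-(prop-1-yn-1-yl)benzoate | CC#Cc1cc(OCc2ccccc2)cc(OC)c1C(=O)OC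
F2 | step 11 | methyl 4-(benzyloxy)-3-bromo-6-methoxy-2-(prop-1-yn-1-yl)benzoate | CC#Cc1c(Br)c(OCc2ccccc2)cc(OC)c1C(=O)OC
F3 | step 11 | {2-methoxy-6-(methoxymethyl)-4-[(4-methylbenzenesulfonyl)oxy]benzyl}zinc bromide | Br[Zn]Cc1c(COC)cc(OS(=O)(=O)c2ccc(C)cc2)cc1OC
F4 | step 13 | 4-{[6-(benzyloxy)-8-methoxy-3-methyl-1-oxo-1H-isochromen-5-yl]methyl}-3-methoxy-5-(methoxymethyl)phenyl 4-methylbenzenesulfonate | COCc1cc(OS(=O)(=O)c4ccc(C)cc4)cc(OC)c1Cc1c(OCc3ccccc3)cc(OC)c2c(=O)oc(C)cc12
F5 | step 13 | 4-(benzyloxy)-3-[4-hydroxy-2-methoxy-6-(methoxymethyl)benzyl]-6-methoxy-2-(2-oxopropyl)benzoic acid | CC(=O)Cc1c(Cc2c(COC)cc(O)cc2OC)c(OCc2ccccc2)cc(OC)c1C(=O)O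
F0 | step 14 | none | none
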